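the same everywhere: J 14 mM (held)
- summer: Z 0.036 M; run made earlier
- midnight: Z 0.080 M; run made earlier
- flask: Z 0.053 M; time 12 h

| run | time / h | G / % |
|---|---|---|
| summer | 0.833 | 0 |
| summer | 2.00 | 0 |
| summer | 4.00 | 1 |
| summer | 6.00 | 7 |
| summer | 8.00 | 6 |
| summer | 12.0 | 8 |
| summer | 15.0 | 15 |
| midnight | 1.00 | 0 |
| midnight | 2.00 | 2 |
| midnight | 2.50 | 1 |
| midnight | 4.00 | 0 |
| midnight | 6.00 | 3 |
| midnight | 10.0 | 8 |
| midnight | 15.0 | 17 |

(standard deviation of a reading: 1.5 percentage points)

- what was read earlier has a scatter of 1.5 percentage points, one standard deviation
- at the start none of J is in solution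

- Monday's: doubling the transfer coefficient of J, all else as stated
- Saturday's: doubling the saturation concentration of J, all else as stated

- G at 12 h, in percent of the Z charged
- the change that raises the amount of G at 12 h, in percent of the Z charged most ("none" if none brings more than 2 percentage points) (Monday's / Saturday's / none)
- amount of G at 12 h, in percent of the Z charged, after Monday's

- A one-step world, Z going straight to G under fixed conditions, has its highest rate at the start, but the summer and midnight runs do not: up to 4.00 h their readings average 0.00125 h⁻¹ of the charge, a figure the scatter of 1.5 percentage points does not separate from zero.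
- Between 6.00 h and 15.0 h the two runs climb on average by 0.0122 h⁻¹ of the charge; this mean slope, the late rate, replaces the curve by one straight line and reads ten times the early rate.
- The two charges differ by a factor of 2.22, yet the readings at 15.0 h stand at 15% and 17%, so one rate in fractions of the charge is taken over to the flask at 0.053 M.
- Stepping back from their mean of 16.0% at the late rate puts the line at 12.3% at 12 h.
- But the curve still bends upward, and a parabola through the origin and that mean stands at 10.2% at 12 h, 2.1 points below the line, so this reckoning commits to the parabola's figure.
- The forecast, a separate judgement, says 10.5%, a little higher than this reckoning; it names Saturday's and expects 18% after Monday's: “I read the lag as slow J dissolution”.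
- The flask gives 10.9% at 12 h, 11.0% after Monday's, and Saturday's is the better change.

    Q ⇌ E (K = 0.690, k = 0.740 h⁻¹)
    Z → Q (k = 0.170 h⁻¹)
    J ⇌ X, rate k3*(csat - [X]) (kL = 5.60 h⁻¹)
    X + E → G (k = 3.30 M⁻¹ h⁻¹)

- In the flask, X, the dissolved J, stood at 99.8% of saturation at 1.20 h, and Monday's added 0.039 points of G against 9.1 points by Saturday's. From the flask's result, the late rate reaches 25.5% at 24.0 h, where the flask holds 27.4%. For the same charge read at 30 h, it reaches 32.9%, and that flask holds 34.9%.

The earlier runs and the new flask were computed from invented constants, and the scatter is random.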